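Take the ratio of the two products as the number to carry from the elm run into the two new flasks, west and south.

| flask | left-handed substrate | right-handed substrate | reagent | free catalyst | racemization catalyst | remark | time |
|---|---|---|---|---|---|---|---|
| elm | 0.80 M | 0.80 M | 3 equiv | 0.23 mol% | 0.67 mol% | run made earlier |  |
| west | 0.80 M | 0.80 M | 2.00 equiv | 0.23 mol% | 0.67 mol% |  | 15 h |
| south | 0.80 M | 0.80 M | 2.00 equiv | 0.15 mol% | 0.67 mol% |  | 15 h |

elm run (percent of the left-handed substrate and right-handed substrate together charged)

| time / h | left-handed product / % | right-handed product / % |
|---|---|---|
| 0.250 | 32.5 | 14.8 |
| 0.417 | 43.0 | 19.5 |
| 0.667 | 51.0 | 23.1 |
| 1.00 | 58.5 | 24.6 |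
| 2.00 | 66.6 | 28.7 |
| 3.00 | 68.3 | 29.6 |

(scatter of a reading: 0.5 percentage points)

- free catalyst is single-handed; left-handed substrate and right-handed substrate are mirror images of each other, charged as a racemate, each of them at the stated concentration
- the earlier runs were read with a standard deviation of 0.5 percentage points
- an excess is the difference of the two amounts in percent of their sum
- an excess is below zero if the other one leads
- no earlier run changes the charge of free catalyst; that part of a forecast is a guess

1. the winner by excess of left-handed product over right-handed product in the product; "neither" if no more than 2 percentage points parts them (west / south / neither)
2. excess of left-handed product over right-handed product in the product at the end, west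
3. excess of left-handed product over right-handed product in the product at the end, south

1. In elm I read left-handed product at 68.3% after 3.00 h, more than the 50% that the charged left-handed substrate could supply, so the racemization catalyst was turning right-handed substrate into left-handed substrate while the free catalyst worked.

2. I took that last reading's left-handed product over its right-handed product, which gave 2.31; the excess is this ratio less one, over the ratio plus one, here 39.6%.

3. I assumed that reagent and free catalyst entered the rates of both products in the same way, with reagent used up and free catalyst handed back, so as long as the two substrates stayed nearly equal, those charges cancelled from the ratio; the free catalyst part was a guess, since no earlier run changed it.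

4. In west and south, 2.00 equiv meant one reagent for each molecule of the two substrates, so the rate fell as the square of one concentration, whereas elm's 3 equiv kept a surplus. Still, elm had made 97.9% product in 3.00 h, so I took 15 h as close to finished.

5. The weak link was a single reading with a scatter of 0.5 percentage points, so I summed all six readings of each product and took s, the product ratio as read in elm, as their quotient, 2.28. That gave me 39.0% for both flasks, hence neither.

The forecast said neither, with 39% for west and 38.5% for south, holding that “the excess reflects the intrinsic rate ratio”; my south figure stood slightly above its own.

The flasks gave neither, with 40.7% in west and 41.3% in south.

    reagent + free catalyst + right-handed substrate → free catalyst + right-handed product (k = 404 L² mol⁻² h⁻¹)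
    left-handed substrate + racemization catalyst ⇌ right-handed substrate + racemization catalyst, rate k2*[racemization catalyst]*[left-handed substrate] forward; the back reaction follows from the equilibrium constant (k = 1550 L mol⁻¹ h⁻¹)
    reagent + free catalyst + left-handed substrate → free catalyst + left-handed product (k = 1010 L² mol⁻² h⁻¹)
    reagent + free catalyst → spent catalyst B (k = 0.0260 L mol⁻¹ h⁻¹)
    racemization catalyst → spent catalyst A (k = 0.162 h⁻¹)

In south, half of the turnover to left-handed product was done by 0.685 h, well inside the 4.3 h half-life of the racemization catalyst, and at 15.0 h that catalyst stood at 8.80% of its charge, with left-handed substrate at 2.47% and right-handed substrate at 2.56%. Against my s of 2.28, the excess of west corresponds to a product ratio of 2.37, and that of south to 2.41.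

The readings come from a simulation from invented constants; the scatter is artificial.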